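All runs are calculated for substances that don't exist.

The unit of count here is one turnover: each electrophile that becomes target frees one acid set free, which then meets free base, nucleophile or electrophile. So c(free base) is best counted in equivalents per electrophile, and side product in parts per part of target, a plain selectivity factor.

| setting | epsilon | theta | gamma | Tuesday's | Wednesday's | Monday's |
|---|---|---|---|---|---|---|
| electrophile | 0.050 M | 0.050 M | 0.050 M | 0.050 M | 0.050 M | 0.050 M |
| nucleophile | 0.050 M | 0.050 M | 0.050 M | 0.0500 M | 0.0500 M | 0.0500 M (fed, over 8.0 min) |
| free base | 0.075 M | 0.037 M | 0.15 M | 0.0750 M (fed, over 8.0 min) | 0.0750 M | 0.0750 M |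
| remark | run made earlier | run made earlier | run made earlier | all else is in the flask from the start; the feed brings no volume worth counting | everything together at the start | all else is in the flask from the start; the feed brings no volume worth counting |
| time |  |  |  | 20 min | 20 min | 20 min |

- epsilon (time / min: target / %, side product / %, electrophile / %): 0.667: 57.4, 0.7, 41.1; 2.00: 78.7, 2.2, 18.7; 3.00: 84.9, 2.6, 12.1; 5.00: 90.7, 2.3, 6.8; 8.00: 93.7, 2.8, 3.3; 10.0: 94.9, 2.7, 2.2; 12.0: 95.1, 3.1, 1.4
- theta (time / min: target / %, side product / %, electrophile / %): 0.833: 59.9, 1.5, 38.1; 2.50: 78.3, 3.7, 18.4; 5.00: 86.5, 6.3, 9.0; 6.00: 87.5, 5.5, 6.2; 10.0: 90.4, 6.7, 2.5; 12.0: 90.7, 7.1, 1.6; 15.0: 91.6, 7.1, 0.8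
- gamma (time / min: target / %, side product / %, electrophile / %): 0.833: 65.8, 0.6, 33.6; 2.50: 86.7, 1.4, 12.3; 5.00: 93.6, 1.7, 5.9; 6.00: 94.4, 1.5, 4.4; 10.0: 96.0, 1.4, 1.8; 12.0: 96.7, 1.7, 1.8; 15.0: 96.9, 1.4, 1.1

(scatter of a reading: 0.3 percentage points)

- steps thought possible: electrophile + nucleophile -> acid set free + target; nucleophile + acid set free <-> protonated nucleophile; acid set free + free base <-> salt of the base; electrophile + acid set free -> side product

* the flask that comes out highest in share of target in target plus side product, or "all alike" when all lie within 1.5 percentage points (Tuesday's / Wednesday's / Monday's / all alike)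
* share of target in target plus side product at the end, Tuesday's
* share of target in target plus side product at the end, Wednesday's
* share of target in target plus side product at the end, Monday's

The last rows of the tables carry the argument. The theta run, at 0.740 equivalents, ends with 7.1% side product against 91.6% target. The epsilon run, at 1.50 equivalents, ends with 3.1% against 95.1%, and the gamma run, at 3.00 equivalents, with 1.4% against 96.9%. Equivalents times parts of side product per part of target gives 0.0574, 0.0489 and 0.0433. Their mean, 0.0499, is the loss count: parts of side product per part of target at one equivalent of free base.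

For Wednesday's flask the count gives a share of 96.8%. Monday's flask holds the same free base from the start, so this count gives it the same share. In Tuesday's flask the feed has delivered 8.34% of its free base by 0.667 min, when the epsilon run already shows 57.4% target. Half the charge, the mean delivered during the feed, gives 93.8%, so this reckoning expects less for Tuesday's than for Wednesday's.

The forecast names Wednesday's, with 88% for Tuesday's, 97% for Wednesday's and 95.8% for Monday's, on the ground that “It forms mainly while electrophile is high, then plateaus”. For Tuesday's and Monday's it stands lower than this count.

Wednesday's comes out highest at 96.8%, against 90.7% for Tuesday's and 95.3% for Monday's, with these steps: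

    electrophile + nucleophile → acid set free + target (k = 1.30 /M/s)
    nucleophile + acid set free ⇌ protonated nucleophile, settled at all times (K = 300 /M)
    acid set free + free base ⇌ salt of the base (K = 1300 /M, k = 1.40 /M/s)
    electrophile + acid set free → side product (k = 0.150 /M/s)

Free base averaged 0.0169 M over the first 8.0 min in Tuesday's flask, against 0.0407 M in Wednesday's. Read backwards, Tuesday's share corresponds by the loss count to 0.483 equivalents, out of 1.50 charged. Read forwards, 0.380 equivalents give 88.4%, and the neighbour of Wednesday's flask with 0.019 M of free base gives 86.7%.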